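# Synthesis plan for ebenfuran V (17) by low-valent titanium closure of the furan C2=C3 bond

## The problem

Ebenfuran V (17) is a 2-arylbenzofuran in which benzo ring A is fused to furan ring C, C2 carries the 2,4-dihydroxyphenyl ring B and C3 a formyl group. It has no stereocenter, so the task is one of regiochemistry and of the order in which functional groups appear. Ring A has a single CH at C7: O1 and the free C4 hydroxyl both flank the fusion carbon C3a and must be told apart, and the 3-hydroxy-3-methylbutyl chain must sit at C5, between the C4 oxygen and the C6 methoxyl. Three groups limit what can be done late: the aldehyde, open to reduction and oxidation alike; three free phenols on electron-rich rings, which tolerate neither oxidants nor strong base; and the tertiary alcohol, which lies ortho to the C4 hydroxyl and can dehydrate or close to a 2,2-dimethylchroman under acid. The feature that opens the route is the C2=C3 bond of ring C. C3 is bonded to C3a and can be the carbonyl carbon of an acetyl group on ring A, while C2 is bonded to O1 and to ring B and can be the carboxyl carbon of a ring B benzoic acid held on O1 as an aryl ester. With O1, C7a and C3a already in place, a reductive carbonyl–carbonyl coupling then closes ring C. The price is that C3 emerges with a methyl group, which has to be raised to the aldehyde afterwards.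

## Retrosynthesis

**17 from 16.** The three phenolic O–H bonds are traced back to benzyl ethers in 16. One neutral hydrogenolysis frees all three phenols at the very end, so the electron-rich triphenol never meets acid, base or an oxidant. The forward step must stop before the aldehyde is reduced.

**16 from 15.** The formyl carbon is traced back to the C3 methyl group of 15. This adjustment is imposed by the key step, which delivers C3 with the former acetyl methyl attached. The methyl group sits on the enol-ether-like C3 of the furan and is flanked by two electron-rich aryl systems, so it is the most activated C–H position in 15. A Riley oxidation is asked to spare the benzyl ethers and the tertiary alcohol.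

**15 from 14.** The tertiary C–O bond of the side chain is removed, leaving the prenyl alkene of 14. Carrying the chain as an alkene through the reductive, Lewis acidic key step avoids a silyl ether and its later removal. Hydration must precede the methyl oxidation, because a prenyl group would itself suffer allylic oxidation. The forward reaction has to be a Markovnikov hydration under neutral conditions that does not touch the furan double bond.

**14 from 13 (key disconnection).** The C2=C3 bond is cut into two carbonyl groups of like polarity: the acetyl carbonyl on C3a and the carbonyl of a 2,4-bis(benzyloxy)benzoate on O1, both in keto ester 13. A polar closure would require an umpoled carbon at one end. A cross-coupling approach would need a prebuilt benzofuran. Here the two aromatic halves are joined by an ordinary O-acylation and the ring closes intramolecularly. The precursor has one ring fewer and is assembled from a phenol and an acid. The forward step needs low-valent titanium to couple a hindered 2,6-dioxygenated aryl ketone with an electron-rich aryl ester faster than either is simply reduced.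

**13 from 8 and 11.** The ester C–O bond is cut to phenol 8 and acid 11, the acid being activated as chloride 12. Phenol 8 has only one free hydroxyl, so the oxygen that becomes O1 is fixed without any selectivity question. Non-enolizing amine conditions are required so that the ortho-acyloxy ketone does not undergo Baker–Venkataraman acyl migration.

**8 from 5.** The bond between ring A and the prenyl CH2 is cut, and the prenyl group is returned to the phenolic oxygen para to it, giving prenyl ether 5. The neighbouring option is direct C-prenylation of 1. That reaction is low-yielding and leaves two hydroxyls to be distinguished by sterics alone, followed by benzylation of a chelated phenol in the presence of a base-sensitive aryl ester. The Claisen–Cope sequence instead places the chain para to the oxygen that is released. That oxygen is exactly the one that must become O1, and the other oxygen is already benzylated. In the forward direction the second [3,3] shift has to outrun enolization of the first dienone 6, so that the chain passes on through dienone 7.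

**5 from 3 and 4; 3 from 1 and 2.** Two ether C–O bonds are cut. Acetophenone 1 is symmetric, so the first benzylation raises no regiochemical question. The remaining hydroxyl is chelated to the acetyl group, which favours the mono-ether 3, and it is then O-prenylated under more forcing conditions with 4.

**11 from 9 and 2.** The two benzyl ether C–O bonds of the ring B acid are cut. Acid 9 is benzylated exhaustively with three equivalents of 2 to ester 10, and saponification of the ester then gives 11.

## Roads not taken

Alternative 1: benzannulation of a furylketene to build ring A.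
- Cut: four bonds of ring A (C7–C7a, C6–C7, C4–C5, C3a–C4). The precursors are the furyl diazoketone A1, which already carries ring B and a C3 ester, and the methoxyalkyne A2, which carries the side chain.
- Key step: irradiation of A1 triggers a Wolff rearrangement. A [2+2] cycloaddition to A2, four-electron ring opening and a six-electron electrocyclization onto the furan β-carbon follow, ending in phenol A3.
- Merits: the placement of the hydroxyl, chain and methoxyl on ring A follows from the connectivity of the cascade. The C4 hydroxyl is delivered free, and C3 is already at the carboxyl oxidation level. In regiochemical security this is better than the chosen plan.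
- Weak points for this target: A1 needs a trisubstituted furan and a diazo transfer. A2 is a sensitive alkynyl ether that has to be made in several steps. The closure must engage a furan carbon next to an ester. The ester of A3 then needs reduction and re-oxidation to reach the aldehyde.
- Comparison: the chosen plan answers with four commercial starting materials (1, 2, 4 and 9), nine steps without photochemistry and a ring closure of known type. Its regiochemistry rests on the Claisen–Cope step and not on the ring construction itself.

Alternative 2: acid-induced ring switch of a 2'-hydroxyisoflavone.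
- Cut: the O1–C2 bond. The benzofuran is traced back to isoflavone A4, in which the future ring A is the 3-aryl group with one free ortho hydroxyl. The other ortho oxygen is tied up in a dihydrocoumarin lactone that also holds the side-chain carbons.
- Key step: under HBF4·OEt2 the free hydroxyl of A4 attacks the chromone carbonyl carbon and water is lost. The cation so formed is trapped by methanol, giving the racemic cyclic acetal A5.
- Merits: the formyl carbon is present at the aldehyde oxidation level from the beginning, masked as the acetal. The lactone protects the C4 oxygen and later yields the tertiary alcohol by double methyl addition. No late C–H oxidation and no hydrogenolysis beside a free aldehyde are needed, which is better than the chosen plan on both counts.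
- Weak points for this target: A4 requires joining a chromone to a doubly ortho-substituted aryl unit. The chromone carbonyl is a weak electrophile and needs forcing acid. Acidic methanol can open the lactone and so destroy the distinction between the two ortho oxygens. The final acetal hydrolysis exposes the tertiary alcohol and the free C4 hydroxyl to acid, which invites chroman formation.
- Comparison: the chosen plan is shorter and keeps acid away from the end game. Against the better oxidation-state economy of this alternative it has to set one well-understood oxidation of an activated methyl group.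

Alternative 3: carboxyl-directed lactonization to a coumestan, then half-reduction.
- Cut: the C2'–O bond of ring B. The 2-arylbenzofuran-3-carboxylic acid A6 has only a 4-benzyloxyphenyl group on C2.
- Key step: Pd(OAc)2 with PhI(OAc)2 oxidizes A6 at the ortho C–H of that ring under carboxyl direction and closes the six-membered lactone of coumestan A7.
- Merits: ring B starts with a single oxygen. The aldehyde oxidation level is reached from A7 by half-reduction of its lactone carbonyl. No methyl oxidation of an electron-rich heteroarene is needed, which is better than the chosen plan at that point.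
- Weak points for this target: the key step does not build ring C, so A6 still has to be made by a separate benzofuran synthesis, and the route is longer. A hypervalent iodine oxidant with divalent palladium meets a very electron-rich benzofuran and a tertiary silyl ether. Half-reduction of the aryl lactone of A7 tends to run on to full reduction, because the phenoxide leaves easily.
- Comparison: the chosen plan builds the heterocycle and joins both aryl halves in one step. It accepts the late oxidation as the cost.

Key step: step 6

## Route

Remark: low-valent titanium generated from TiCl3 and zinc is taken to leave aryl benzyl ethers, the aryl methyl ether and an isolated trisubstituted alkene untouched, as ethers and unactivated alkenes normally are under McMurry conditions.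

Step 1
Reactants: 1 2',6'-dihydroxy-4'-methoxyacetophenone; 2 benzyl bromide
Product: 3 2'-(benzyloxy)-6'-hydroxy-4'-methoxyacetophenone
Conditions: BnBr (1.05 equiv), K2CO3, acetone, reflux
Reagents that add atoms: none
Why: Williamson etherification of a symmetric diphenol; after the first alkylation the remaining hydroxyl is held in a hydrogen bond to the acetyl carbonyl and is much less nucleophilic, so the mono-ether should predominate.

Step 2
Reactants: 3 2'-(benzyloxy)-6'-hydroxy-4'-methoxyacetophenone; 4 1-bromo-3-methylbut-2-ene (prenyl bromide)
Product: 5 2'-(benzyloxy)-4'-methoxy-6'-(3-methylbut-2-en-1-yloxy)acetophenone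
Conditions: prenyl bromide (1.5 equiv), K2CO3, DMF, 60 °C
Reagents that add atoms: none
Why: Williamson O-alkylation of the chelated phenol, which needs the dipolar solvent and gentle heating; the phenoxide attacks the primary allylic carbon, so the unrearranged prenyl ether is expected.

Step 3
Reactants: 5 2'-(benzyloxy)-4'-methoxy-6'-(3-methylbut-2-en-1-yloxy)acetophenone
Product: 8 1-[2-(benzyloxy)-6-hydroxy-4-methoxy-3-(3-methylbut-2-en-1-yl)phenyl]ethanone, via ortho dienone 6 (not isolated), via para dienone 7 (not isolated)
Conditions: N,N-diethylaniline, 200–210 °C, argon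
Reagents that add atoms: none
Why: Claisen–Cope (para-Claisen) rearrangement, known for prenyl ethers of 2-acyl-3,5-dialkoxyphenols; the first [3,3] shift gives the crowded ortho dienone 6 with a 1,1-dimethylallyl group, a second [3,3] shift moves the chain to the para carbon as a normal prenyl group in 7, and enolization gives 8. The chain therefore ends between the benzyloxy and methoxy groups and the released hydroxyl is the one next to the ring CH.

Step 4
Reactants: 9 2,4-dihydroxybenzoic acid; 2 benzyl bromide
Product: 11 2,4-bis(benzyloxy)benzoic acid, via benzyl 2,4-bis(benzyloxy)benzoate 10 (not isolated)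
Conditions: BnBr (3.3 equiv), K2CO3, DMF, 70 °C; then NaOH, MeOH–THF–H2O, reflux; HCl work-up
Reagents that add atoms: benzyl bromide, BrCc1ccccc1; sodium hydroxide, [Na+].[OH-]
Why: exhaustive Williamson benzylation of the carboxylate and both phenols consumes three equivalents of benzyl bromide, two of which supply the ether benzyl groups that remain in 11; saponification of the crude ester 10 then removes the third benzyl group as benzyl alcohol, hydroxide delivering the acid oxygen, and the aryl benzyl ethers are stable to hydroxide.

Step 5
Reactants: 11 2,4-bis(benzyloxy)benzoic acid; 8 1-[2-(benzyloxy)-6-hydroxy-4-methoxy-3-(3-methylbut-2-en-1-yl)phenyl]ethanone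
Product: 13 2-acetyl-3-(benzyloxy)-5-methoxy-4-(3-methylbut-2-en-1-yl)phenyl 2,4-bis(benzyloxy)benzoate, via 2,4-bis(benzyloxy)benzoyl chloride 12 (not isolated)
Conditions: (COCl)2, cat. DMF, CH2Cl2, 0 °C to rt, concentrate; then 8, Et3N, cat. DMAP, CH2Cl2, 0 °C to rt
Reagents that add atoms: none
Why: acid chloride formation and DMAP-catalysed O-acylation of the only free phenol, so the ester can sit only on the oxygen that becomes O1; the amine base does not enolize the ketone at room temperature, which should keep Baker–Venkataraman acyl migration away.

Step 6
Reactants: 13 2-acetyl-3-(benzyloxy)-5-methoxy-4-(3-methylbut-2-en-1-yl)phenyl 2,4-bis(benzyloxy)benzoate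
Product: 14 4-(benzyloxy)-2-[2,4-bis(benzyloxy)phenyl]-6-methoxy-3-methyl-5-(3-methylbut-2-en-1-yl)-1-benzofuran
Conditions: TiCl3, Zn dust, DME, reflux 2 h; then 13 in DME added slowly by syringe pump, reflux, argon
Reagents that add atoms: none
Why: McMurry-type oxo-ester coupling, the known low-valent titanium cyclization of ortho-acyloxyaryl ketones to 2,3-disubstituted benzofurans. Electron transfer from low-valent titanium to the aryl ketone gives a titanium-bound ketyl at the future C3. This carbon adds to the ester carbonyl held ortho to it in a 5-exo-trig closure, forming the C2–C3 bond and a titanium 2,3-diolate of a dihydrobenzofuran. Both C–O bonds are then broken on titanium, driven by the strength of the Ti–O bond and by aromatization of ring C, which leaves the C2=C3 double bond. No stereocenter is formed. The step needs intramolecular coupling to beat pinacol dimerization and plain reduction of the ketone; the ortho relationship of the two carbonyl groups and slow addition at high dilution should secure this. It also needs chemoselectivity for the two carbonyl groups over the benzyl ethers, the methyl ether and the prenyl alkene, none of which is reducible by this reagent. Regiochemistry is not decided here, since the ester was placed on the correct oxygen in steps 3 and 5.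

Step 7
Reactants: 14 4-(benzyloxy)-2-[2,4-bis(benzyloxy)phenyl]-6-methoxy-3-methyl-5-(3-methylbut-2-en-1-yl)-1-benzofuran
Product: 15 4-{4-(benzyloxy)-2-[2,4-bis(benzyloxy)phenyl]-6-methoxy-3-methyl-1-benzofuran-5-yl}-2-methylbutan-2-ol
Conditions: Co(acac)2 (20 mol%), PhSiH3, O2 (1 atm), THF–i-PrOH, rt
Reagents that add atoms: dioxygen, O=O
Why: Mukaiyama hydration; hydrogen-atom transfer from a cobalt hydride to the trisubstituted alkene gives the tertiary radical, which is trapped by O2 and reduced to the Markovnikov alcohol under neutral conditions. The aromatic, tetrasubstituted furan double bond should not take part.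

Step 8
Reactants: 15 4-{4-(benzyloxy)-2-[2,4-bis(benzyloxy)phenyl]-6-methoxy-3-methyl-1-benzofuran-5-yl}-2-methylbutan-2-ol
Product: 16 4-(benzyloxy)-2-[2,4-bis(benzyloxy)phenyl]-5-(3-hydroxy-3-methylbutyl)-6-methoxy-1-benzofuran-3-carbaldehyde
Conditions: SeO2 (1.5 equiv), 1,4-dioxane (trace H2O), 90–100 °C
Reagents that add atoms: selenium dioxide, O=[Se]=O
Why: Riley oxidation of a methyl group on the furan C3, activated like an allylic position of an enol ether; the aldehyde is a vinylogous formate and should resist further oxidation. The tertiary alcohol and the benzyl ethers have no reactive C–H bond of comparable activation.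

Step 9
Reactants: 16 4-(benzyloxy)-2-[2,4-bis(benzyloxy)phenyl]-5-(3-hydroxy-3-methylbutyl)-6-methoxy-1-benzofuran-3-carbaldehyde
Product: 17 2-(2,4-dihydroxyphenyl)-4-hydroxy-5-(3-hydroxy-3-methylbutyl)-6-methoxy-1-benzofuran-3-carbaldehyde (ebenfuran V)
Conditions: H2 (1 atm), 10% Pd/C, EtOAc, rt, stopped at full debenzylation
Reagents that add atoms: none
Why: catalytic hydrogenolysis of three aryl benzyl ethers under neutral conditions; the aldehyde is a deactivated vinylogous ester carbonyl, so debenzylation in an aprotic solvent should be faster than carbonyl reduction, and no acid is present to cyclize the tertiary alcohol onto the C4 hydroxyl.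

## Compound list

1 | 2',6'-dihydroxy-4'-methoxyacetophenone | CC(=O)c1c(O)cc(OC)cc1O | starting material
2 | benzyl bromide | BrCc1ccccc1 | starting material
3 | 2'-(benzyloxy)-6'-hydroxy-4'-methoxyacetophenone | CC(=O)c1c(O)cc(OC)cc1OCc1ccccc1 | intermediate
4 | 1-bromo-3-methylbut-2-ene (prenyl bromide) | CC(C)=CCBr | starting material
5 | 2'-(benzyloxy)-4'-methoxy-6'-(3-methylbut-2-en-1-yloxy)acetophenone | CC(=O)c1c(OCC=C(C)C)cc(OC)cc1OCc1ccccc1 | intermediate
6 | ortho dienone: racemic 2-acetyl-3-(benzyloxy)-5-methoxy-6-(2-methylbut-3-en-2-yl)cyclohexa-2,4-dien-1-one | CC(=O)C1=C(OCc2ccccc2)C=C(OC)C(C(C)(C)C=C)C1=O | intermediate (not isolated)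
7 | para dienone: racemic 2-acetyl-3-(benzyloxy)-5-methoxy-4-(3-methylbut-2-en-1-yl)cyclohexa-2,5-dien-1-one | CC(=O)C1=C(OCc2ccccc2)C(CC=C(C)C)C(OC)=CC1=O | intermediate (not isolated)
8 | 1-[2-(benzyloxy)-6-hydroxy-4-methoxy-3-(3-methylbut-2-en-1-yl)phenyl]ethanone | CC(=O)c1c(O)cc(OC)c(CC=C(C)C)c1OCc1ccccc1 | intermediate
9 | 2,4-dihydroxybenzoic acid | O=C(O)c1ccc(O)cc1O | starting material
10 | benzyl 2,4-bis(benzyloxy)benzoate | O=C(OCc1ccccc1)c1ccc(OCc2ccccc2)cc1OCc1ccccc1 | intermediate (not isolated)
11 | 2,4-bis(benzyloxy)benzoic acid | O=C(O)c1ccc(OCc2ccccc2)cc1OCc1ccccc1 | intermediate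
12 | 2,4-bis(benzyloxy)benzoyl chloride | O=C(Cl)c1ccc(OCc2ccccc2)cc1OCc1ccccc1 | intermediate (not isolated)
13 | 2-acetyl-3-(benzyloxy)-5-methoxy-4-(3-methylbut-2-en-1-yl)phenyl 2,4-bis(benzyloxy)benzoate | CC(=O)c1c(OC(=O)c2ccc(OCc3ccccc3)cc2OCc2ccccc2)cc(OC)c(CC=C(C)C)c1OCc1ccccc1 | intermediate
14 | 4-(benzyloxy)-2-[2,4-bis(benzyloxy)phenyl]-6-methoxy-3-methyl-5-(3-methylbut-2-en-1-yl)-1-benzofuran | Cc1c(-c2ccc(OCc3ccccc3)cc2OCc2ccccc2)oc2cc(OC)c(CC=C(C)C)c(OCc3ccccc3)c12 | intermediate
15 | 4-{4-(benzyloxy)-2-[2,4-bis(benzyloxy)phenyl]-6-methoxy-3-methyl-1-benzofuran-5-yl}-2-methylbutan-2-ol | Cc1c(-c2ccc(OCc3ccccc3)cc2OCc2ccccc2)oc2cc(OC)c(CCC(C)(C)O)c(OCc3ccccc3)c12 | intermediate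
16 | 4-(benzyloxy)-2-[2,4-bis(benzyloxy)phenyl]-5-(3-hydroxy-3-methylbutyl)-6-methoxy-1-benzofuran-3-carbaldehyde | O=Cc1c(-c2ccc(OCc3ccccc3)cc2OCc2ccccc2)oc2cc(OC)c(CCC(C)(C)O)c(OCc3ccccc3)c12 | intermediate
17 | 2-(2,4-dihydroxyphenyl)-4-hydroxy-5-(3-hydroxy-3-methylbutyl)-6-methoxy-1-benzofuran-3-carbaldehyde (ebenfuran V) | COc1cc2oc(-c3ccc(O)cc3O)c(C=O)c2c(O)c1CCC(C)(C)O | target

## Step count and risks

Total: 9 steps. Longest linear sequence: 8 steps (steps 1, 2, 3, 5, 6, 7, 8, 9); step 4 supplies the acid for step 5.

**Step 6 (key step).** The ketone is twisted and hindered, so it may be reduced only as far as the carbinol or couple intermolecularly. The electron-rich benzoate carbonyl is a poor acceptor for the ketyl, so reductive loss of the acyl group back to the phenol may compete. Prolonged exposure to the reductant may also start to cleave benzyl ethers. A more active reagent (TiCl3 reduced with C8K) is the first adjustment. The fallback changes the ring closure. It sets out from 8, which is O-alkylated with ethyl bromoacetate under K2CO3 in hot DMF. The ester enolate then condenses onto the acetyl group in the same pot (Rap–Stoermer-type aldol closure and dehydration) to give ethyl 4-(benzyloxy)-6-methoxy-3-methyl-5-(3-methylbut-2-en-1-yl)-1-benzofuran-2-carboxylate F1. Saponification gives 4-(benzyloxy)-6-methoxy-3-methyl-5-(3-methylbut-2-en-1-yl)-1-benzofuran-2-carboxylic acid F2. A decarboxylative cross-coupling of F2 with 2,4-bis(benzyloxy)-1-bromobenzene F3 follows, using the zerovalent palladium complex Pd(P(t-Bu)3)2 with Cs2CO3 in hot DMF. F3 is obtained by benzylation of 4-bromoresorcinol. The coupling installs ring B at C2 and returns to the route at 14.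

**Step 3.** The ortho dienone may enolize before the second shift, which would leave a reverse-prenyl group on the ring CH position. The prenyl group may also be lost thermally. The fallback sets out from 1. It is C-prenylated directly with 4 in aqueous KOH to 1-[2,6-dihydroxy-4-methoxy-3-(3-methylbut-2-en-1-yl)phenyl]ethanone F4. The less hindered hydroxyl, next to the ring CH, is acylated with chloride 12 (Et3N, DMAP) to give 2-acetyl-3-hydroxy-5-methoxy-4-(3-methylbut-2-en-1-yl)phenyl 2,4-bis(benzyloxy)benzoate F5. The remaining chelated hydroxyl is then benzylated under neutral Mitsunobu conditions (BnOH, PPh3, DIAD), which avoids base-induced acyl migration, and the route is rejoined at 13.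

**Step 8.** The oxidation may stall at the carbinol or run on to the acid. Selenous acid may dehydrate the tertiary alcohol and then attack the new alkene. Selenium may also be incorporated into the electron-rich rings. The fallback sets out from 15 and uses hydride abstraction in place of selenium chemistry. DDQ in wet CH2Cl2 at 0 °C removes hydride from the methyl group and water captures the stabilized benzofuranylmethyl cation, giving {4-(benzyloxy)-2-[2,4-bis(benzyloxy)phenyl]-5-(3-hydroxy-3-methylbutyl)-6-methoxy-1-benzofuran-3-yl}methanol F6. MnO2 in CH2Cl2 then oxidizes this activated primary alcohol selectively to 16.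

**Step 9.** The third benzyl ether, on the crowded C4 oxygen, may be cleaved slowly enough that the aldehyde is reduced to the carbinol or the methyl group in the meantime. The fallback changes the order of events and sets out from 15. Hydrogenolysis before the oxidation gives 2-(2,4-dihydroxyphenyl)-5-(3-hydroxy-3-methylbutyl)-6-methoxy-3-methyl-1-benzofuran-4-ol F7, which is handled under argon. TBSCl and imidazole in DMF silylate the three phenols but not the tertiary alcohol, giving 4-{4-(tert-butyldimethylsilyloxy)-2-[2,4-bis(tert-butyldimethylsilyloxy)phenyl]-6-methoxy-3-methyl-1-benzofuran-5-yl}-2-methylbutan-2-ol F8. Riley oxidation as in step 8 gives 4-(tert-butyldimethylsilyloxy)-2-[2,4-bis(tert-butyldimethylsilyloxy)phenyl]-5-(3-hydroxy-3-methylbutyl)-6-methoxy-1-benzofuran-3-carbaldehyde F9. Bu4NF buffered with acetic acid in THF then removes the silyl groups and reaches 17 without any reductant near the aldehyde.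

## Further compounds

F1 | step 6 | ethyl 4-(benzyloxy)-6-methoxy-3-methyl-5-(3-methylbut-2-en-1-yl)-1-benzofuran-2-carboxylate | CCOC(=O)c1oc2cc(OC)c(CC=C(C)C)c(OCc3ccccc3)c2c1C
F2 | step 6 | 4-(benzyloxy)-6-methoxy-3-methyl-5-(3-methylbut-2-en-1-yl)-1-benzofuran-2-carboxylic acid | OC(=O)c1oc2cc(OC)c(CC=C(C)C)c(OCc3ccccc3)c2c1C
F3 | step 6 | 2,4-bis(benzyloxy)-1-bromobenzene | Brc1ccc(OCc2ccccc2)cc1OCc1ccccc1
F4 | step 3 | 1-[2,6-dihydroxy-4-methoxy-3-(3-methylbut-2-en-1-yl)phenyl]ethanone | CC(=O)c1c(O)cc(OC)c(CC=C(C)C)c1O
F5 | step 3 | 2-acetyl-3-hydroxy-5-methoxy-4-(3-methylbut-2-en-1-yl)phenyl 2,4-bis(benzyloxy)benzoate | CC(=O)c1c(OC(=O)c2ccc(OCc3ccccc3)cc2OCc2ccccc2)cc(OC)c(CC=C(C)C)c1O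
F6 | step 8 | {4-(benzyloxy)-2-[2,4-bis(benzyloxy)phenyl]-5-(3-hydroxy-3-methylbutyl)-6-methoxy-1-benzofuran-3-yl}methanol | OCc1c(-c2ccc(OCc3ccccc3)cc2OCc2ccccc2)oc2cc(OC)c(CCC(C)(C)O)c(OCc3ccccc3)c12
F7 | step 9 | 2-(2,4-dihydroxyphenyl)-5-(3-hydroxy-3-methylbutyl)-6-methoxy-3-methyl-1-benzofuran-4-ol | Cc1c(-c2ccc(O)cc2O)oc2cc(OC)c(CCC(C)(C)O)c(O)c12
F8 | step 9 | 4-{4-(tert-butyldimethylsilyloxy)-2-[2,4-bis(tert-butyldimethylsilyloxy)phenyl]-6-methoxy-3-methyl-1-benzofuran-5-yl}-2-methylbutan-2-ol | Cc1c(-c2ccc(O[Si](C)(C)C(C)(C)C)cc2O[Si](C)(C)C(C)(C)C)oc2cc(OC)c(CCC(C)(C)O)c(O[Si](C)(C)C(C)(C)C)c12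
F9 | step 9 | 4-(tert-butyldimethylsilyloxy)-2-[2,4-bis(tert-butyldimethylsilyloxy)phenyl]-5-(3-hydroxy-3-methylbutyl)-6-methoxy-1-benzofuran-3-carbaldehyde | O=Cc1c(-c2ccc(O[Si](C)(C)C(C)(C)C)cc2O[Si](C)(C)C(C)(C)C)oc2cc(OC)c(CCC(C)(C)O)c(O[Si](C)(C)C(C)(C)C)c12
A1 | alternative 1 | methyl 2-[2,4-bis(benzyloxy)phenyl]-5-(2-diazoacetyl)furan-3-carboxylate | COC(=O)c1cc(C(=O)C=[N+]=[N-])oc1-c1ccc(OCc2ccccc2)cc1OCc1ccccc1
A2 | alternative 1 | triethyl[(6-methoxy-2-methylhex-5-yn-2-yl)oxy]silane | COC#CCCC(C)(C)O[Si](CC)(CC)CC
A3 | alternative 1 | methyl 2-[2,4-bis(benzyloxy)phenyl]-4-hydroxy-6-methoxy-5-[3-methyl-3-(triethylsilyloxy)butyl]-1-benzofuran-3-carboxylate | COC(=O)c1c(-c2ccc(OCc3ccccc3)cc2OCc2ccccc2)oc2cc(OC)c(CCC(C)(C)O[Si](CC)(CC)CC)c(O)c12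
A4 | alternative 2 | 7-(benzyloxy)-3-(7-hydroxy-5-methoxy-2-oxo-3,4-dihydro-2H-chromen-8-yl)-4H-chromen-4-one | O=c1c(-c2c(O)cc(OC)c3CCC(=O)Oc23)coc2cc(OCc3ccccc3)ccc12
A5 | alternative 2 | racemic cyclic methyl acetal of the 6H-benzofuro[3,2-c]chromene, with benzyloxy on ring B and with methoxy and the fused dihydrocoumarin lactone on ring A | COC1Oc2cc(OCc3ccccc3)ccc2-c2oc3cc(OC)c4CCC(=O)Oc4c3c21
A6 | alternative 3 | 4-(benzyloxy)-2-[4-(benzyloxy)phenyl]-6-methoxy-5-[3-methyl-3-(triethylsilyloxy)butyl]-1-benzofuran-3-carboxylic acid | OC(=O)c1c(-c2ccc(OCc3ccccc3)cc2)oc2cc(OC)c(CCC(C)(C)O[Si](CC)(CC)CC)c(OCc3ccccc3)c12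
A7 | alternative 3 | 3,7-bis(benzyloxy)-9-methoxy-8-[3-methyl-3-(triethylsilyloxy)butyl]-6H-benzofuro[3,2-c]chromen-6-one | O=C1Oc2cc(OCc3ccccc3)ccc2-c2oc3cc(OC)c(CCC(C)(C)O[Si](CC)(CC)CC)c(OCc4ccccc4)c3c21
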